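## Structural features

Numbering used throughout: ring A is the 4-hydroxy-3-methylfuran-2(5H)-one (O1, C2 carbonyl, C3 with its methyl, C4 with the enol OH, C5). The chain runs from C6 to C18, and ring B is the furan, joined through its C3 to C18.

Ring A and the chain meet in the exocyclic C5=C6 bond. The SMILES fixes it as E, so C7 stands on the side of C4–OH and away from O1, which is the crowded and thermodynamically weaker arrangement.

C7 (R) and C11 (S) are CH(CH3) centres in a 1,5 relation across C8–C10. They are not next to each other and are too far apart for mutual control. With their methyl groups they form a heptane-2,6-diyl unit of meso-type relative configuration, and each is bonded directly to a vinylic CH (C6, C12).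

C12=C13 (E) and C14=C15 (Z, trisubstituted, C13 cis to C16) form a conjugated diene whose Z half is again the less stable geometry.

The fragile groups are ring B (acid, oxidants, electrophilic halogen), the diene (acid, iodine, light) and ring A. Ring A is an acidic vinylogous carboxylic acid whose C5=C6 bond ends a 1,6-acceptor and can isomerise from E to Z by reversible addition or protonation.

The real difficulty is the 5E geometry next to the C7 stereocentre. Condensation or elimination at C5=C6, and metal-catalysed addition of the carboxyl group to an internal C5–C6 alkyne, both lead to 5Z.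

The key step exploits the C6–C7 bond, which joins a vinylic CH to a secondary carbon bearing only H, CH3 and the chain. Each side can be loaded with its stereochemical information beforehand: C6 as an (E)-C–I bond from an anti iodolactonisation of a terminal alkyne, and C7 as a configurationally defined carbon–metal bond derived from a methyl carbinol.

## Logic of the disconnections

**37 ⇒ 36.** Bond cut: O4–CH2 of the enol protecting group. The free enol of 37 would protonate an organozinc, so O4 stays masked until the end. There is no skeletal gain. The demand is a group that leaves with fluoride rather than with acid or a soft nucleophile, because of the labile 5E bond, the diene and ring B.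

**36 ⇒ 25 + 33 (key).** Bond cut: C6–C7, between the ylidene carbon of ring A and the C7 stereocentre.
- Reason: this is the only cut that lets the 5E geometry and the C7 configuration be made separately, by stereospecific reactions, and then simply transferred. No step has to fight the preference for 5Z.
- Gain: 36 falls into 25, which holds the whole chain, and 33, a small achiral block. The last union is fully convergent.
- Demand: a secondary sp3 carbon must be joined to a hindered alkenyl iodide with retention on both sides and without β-hydride elimination.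
- In one sentence: the (E)-alkenyl iodide 33 is cross-coupled at C6 with the secondary alkylzinc made from 25, with retention at both carbons.

**33 ⇒ 32 ⇒ 31 ⇒ 30.** Bonds cut: O4–CH2, then, after lowering C4 to the carbinol level, O1–C5 and C6–I.
- Reason: anti addition of O1 and iodine across a terminal C5–C6 alkyne puts the C6 substituent trans to O1 by mechanism. At the carbinol level the alkyne is not conjugated to a carbonyl and stays reactive towards iodine.
- Gain: ring A, its exocyclic geometry and the coupling handle all come from an acyclic hydroxy acid.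
- Demand: 5-exo closure over 6-endo, and an oxidation that leaves C6–I alone. The configurations at C3 and C4 do not matter.

**30 ⇒ 29 ⇒ 26 + 27.** Bonds cut: C3–C4 (aldol), plus the ester C–O and the alkynyl C–Si bond. The cut is at the only C–C bond flanked by a carbonyl donor and a carbinol. It gives two small achiral building blocks. The demand is 1,2-addition to the ynal and a hydrolysis mild enough to avoid retro-aldol cleavage.

**25 ⇒ 24 ⇒ 23 ⇒ 9 + 20.** Bonds cut: C7–I (back to C7–O with inversion), O–Si, then C11–C12.
- Reason: C11–C12 is the twin of C6–C7, so the same logic applies and no oxidation-level changes are needed at C12.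
- Gain: the chain falls into a seven-carbon unit that holds both stereocentres and a stereodefined halodiene.
- Demand: retention at C11 and at both alkenes. The iodide at C7 must later be made in the presence of the diene and ring B.

**20 ⇒ 13 + 14 + 15.** Bonds cut: C15–C16 and C13–C14, in one operation. Syn addition of carbon and metal across 14 fixes the 14Z geometry by mechanism, and 15 brings C12–C13 with the E geometry and the next handle. Three simple components replace a stereodefined diene. The demand is regioselective addition to the internal alkyne carbon and substitution of only one C–Cl bond.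

**13 ⇒ 10 + 11.** Bond cut: C18–C3 of ring B. An intact furan is alkylated, which avoids building ring B. The demand is a 3-metalated furan that does not rearrange before it is trapped.

**9 ⇒ 8 ⇒ 7 ⇒ 1 + 2 + 3.** Bonds cut: C11–I (back to C11–O with inversion), the two C9–S bonds, then C8–C9 and C9–C10 in one operation.
- Reason: C7 and C11 are methyl carbinol carbons in disguise, and C9 can serve as a double carbanion.
- Gain: both stereocentres are bought, and the two carbinols leave the flask already differentiated.
- Demand: the first opening must be complete before 3 is added, otherwise diastereomeric purity suffers.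

## Other disconnections considered

**Alternative 1:** the cut that comes to mind first, C5=C6. The C5 anion of the O-methyl tetronate A2 would add to the aldehyde A1. The aldol A3 would then be activated and eliminated, or a C5 phosphonate would be used instead.
- The elimination runs through the stabilised C5 carbanion, so the geometry is set under product-like control. That places the chain next to O1 (5Z), the opposite of what is needed.
- A1 carries an epimerisable centre next to the formyl group, and C6 needs its own oxidation-level changes.
- The chosen plan transfers 5E instead of creating it and never passes through an α-branched aldehyde.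

**Alternative 2:** cuts at C5=C6 and C12=C13 after recognising the meso unit C6–C12. A lipase would acylate one enantiotopic hydroxyl of the meso diol A4 to give the monoacetate A5, and two oxidation and olefination sequences would follow.
- One step would fix the absolute sense of both centres, which is attractive.
- Pure A4 first needs a diastereoselective synthesis or a separation from its racemic isomer.
- Both termini pass through epimerisable aldehydes, and C5=C6 is again made by olefination, so 5E stays unsolved.
- The step count is higher than with purchased carbinol centres.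

**Alternative 3:** cut O1–C5 with the whole chain in place. This is a 5-exo-dig cycloisomerisation of the enynoic acid A6 with AgNO3 or AuCl(PPh3)/AgOTf.
- The carboxylate attacks anti to the metal and protonolysis retains geometry, so H ends up trans to O1 and C7 cis to O1. The mechanism is therefore locked to the 5Z ether A7.
- 6-endo closure also competes for an internal alkyne.
- The chosen plan uses the same anti addition on a terminal alkyne with iodine, so the anti position becomes the place where C7 enters.

Key step: step 14

Remark: the SMILES is read as 5E, 7R, 11S, 12E, 14Z; compounds 29, 30 and 31 are used as racemic mixtures of C3/C4 diastereomers because both centres are erased in step 12; IPent = 1,3-bis[2,6-di(pentan-3-yl)phenyl]imidazol-2-ylidene.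

## Steps

Step 1
Reactants: 1 2-(tert-butyldimethylsilyl)-1,3-dithiane; 2 (S)-2-methyloxirane; 3 (R)-2-methyloxirane
Product: 7 (2R)-1-{2-[(2S)-2-(tert-butyldimethylsilyloxy)propyl]-1,3-dithian-2-yl}propan-2-ol, via lithiated silyl dithiane 4 (not isolated), via lithium alkoxide 5 (not isolated), via silyl-shifted lithio dithiane 6 (not isolated)
Conditions: t-BuLi, Et2O, −78 to −45 °C; 2, −78 to −25 °C; 3, HMPA, Et2O, −78 °C to rt; H2O
Reagents that add atoms: none
Why: Anion relay (silyl dithiane linchpin) coupling: 4 opens 2 at its CH2 terminus, HMPA triggers the 1,4-Brook shift of silicon from C9 to the new alkoxide (5 to 6), and carbanion 6 opens 3, so C8–C9 and C9–C10 form in one flask and the two carbinols come out differentiated. Both stereocentres are bought with the epoxides and stay untouched because attack is at the unsubstituted carbon.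

Step 2
Reactants: 7 (2R)-1-{2-[(2S)-2-(tert-butyldimethylsilyloxy)propyl]-1,3-dithian-2-yl}propan-2-ol
Product: 8 (2R,6S)-6-(tert-butyldimethylsilyloxy)heptan-2-ol
Conditions: Raney Ni (W-2), EtOH, reflux
Reagents that add atoms: none
Why: Reductive desulfurisation with Raney nickel replaces both C9–S bonds by C–H; the silyl ether, the free alcohol and both carbinol centres are inert to it.

Step 3
Reactants: 8 (2R,6S)-6-(tert-butyldimethylsilyloxy)heptan-2-ol
Product: 9 tert-butyl{[(2S,6S)-6-iodoheptan-2-yl]oxy}dimethylsilane
Conditions: PPh3, I2, imidazole, CH2Cl2, −10 °C, dark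
Reagents that add atoms: iodine, II
Why: Appel iodination: iodide displaces the alkoxyphosphonium group in an SN2 step, so the (R)-carbinol gives the (S)-iodide. Low temperature, short time and exclusion of light limit iodide–iodide exchange, which would erode the configuration.

Step 4
Reactants: 10 3-bromofuran; 11 1,3-dibromopropane
Product: 13 3-(3-bromopropyl)furan, via 3-lithiofuran 12 (not isolated)
Conditions: n-BuLi, THF, −78 °C; 11 (5 equiv), HMPA, −78 °C to rt
Reagents that add atoms: none
Why: Bromine–lithium exchange followed by SN2 alkylation. Intermediate 12 is kept at −78 °C until the electrophile is present because it rearranges to the 2-lithio isomer on warming, and the excess of 11 suppresses double alkylation.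

Step 5
Reactants: 13 3-(3-bromopropyl)furan; 14 propyne; 15 (E)-1,2-dichloroethene
Product: 20 3-[(4Z,6E)-7-chloro-4-methylhepta-4,6-dien-1-yl]furan, via Grignard reagent 16 (not isolated), via alkylcopper 17 (not isolated), via alkenylcopper 18 (not isolated), via alkenylzinc bromide 19 (not isolated)
Conditions: Mg, Et2O; CuBr·SMe2, Et2O/Me2S, −45 °C; 14, −25 °C; ZnBr2, THF; 15 (5 equiv), Pd(PPh3)4 (5 mol %), −20 °C to rt
Reagents that add atoms: none
Why: Syn-carbocupration of a terminal alkyne, transmetalation to zinc and Negishi-type coupling: the alkyl group of 17 adds to the internal carbon of 14 and copper to the terminal one on the same face, which places C16 and the metal (later C13) cis and fixes 14Z. Zerovalent palladium inserts into one C–Cl bond of 15, used in excess so that only one chloride reacts, and both alkene geometries are retained.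

Step 6
Reactants: 9 tert-butyl{[(2S,6S)-6-iodoheptan-2-yl]oxy}dimethylsilane; 20 3-[(4Z,6E)-7-chloro-4-methylhepta-4,6-dien-1-yl]furan
Product: 23 tert-butyl{[(2S,6S,7E,9Z)-13-(furan-3-yl)-6,10-dimethyltrideca-7,9-dien-2-yl]oxy}dimethylsilane, via secondary alkyllithium 21 (not isolated), via mixed dialkylzinc 22 (not isolated)
Conditions: t-BuLi (2.2 equiv), pentane/Et2O 3:2, −100 °C; Me3SiCH2ZnBr·LiBr, −100 to −30 °C; 20, PdCl2(IPent)(3-chloropyridine) (5 mol %), THF, −25 °C to rt
Reagents that add atoms: none
Why: Same reaction type as the key step on the simpler partner: iodine–lithium exchange with retention at −100 °C, transmetalation with retention to 22, and Negishi coupling in which zerovalent palladium bearing the bulky carbene inserts into the dienyl C12–Cl bond. C11 (S) comes from 9 with retention, and 12E and 14Z come from 20 with retention.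

Step 7
Reactants: 23 tert-butyl{[(2S,6S,7E,9Z)-13-(furan-3-yl)-6,10-dimethyltrideca-7,9-dien-2-yl]oxy}dimethylsilane
Product: 24 (2S,6S,7E,9Z)-13-(furan-3-yl)-6,10-dimethyltrideca-7,9-dien-2-ol
Conditions: Bu4NF, THF, rt
Reagents that add atoms: none
Why: Fluoride cleavage of a silyl ether, driven by the Si–F bond; the diene, ring B and both stereocentres are not affected by Bu4NF.

Step 8
Reactants: 24 (2S,6S,7E,9Z)-13-(furan-3-yl)-6,10-dimethyltrideca-7,9-dien-2-ol
Product: 25 3-[(4Z,6E,8S,12R)-12-iodo-4,8-dimethyltrideca-4,6-dien-1-yl]furan
Conditions: PPh3, I2, imidazole (premixed), CH2Cl2, −10 °C, dark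
Reagents that add atoms: iodine, II
Why: Second Appel iodination with SN2 inversion, (S)-carbinol to (R)-iodide. The reagents are premixed so that no free iodine meets the diene or ring B, and the reaction is run cold and in the dark.

Step 9
Reactants: 26 ethyl propanoate; 27 3-(trimethylsilyl)prop-2-ynal
Product: 29 ethyl 3-hydroxy-2-methyl-5-(trimethylsilyl)pent-4-ynoate, via lithium enolate 28 (not isolated)
Conditions: LiN(iPr)2, THF, −78 °C; 27; H2O
Reagents that add atoms: none
Why: Aldol addition of an ester lithium enolate to an ynal (1,2-addition) forms C3–C4. The diastereomer ratio and the racemic nature do not matter because C3 and C4 become sp2 in step 12.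

Step 10
Reactants: 29 ethyl 3-hydroxy-2-methyl-5-(trimethylsilyl)pent-4-ynoate
Product: 30 3-hydroxy-2-methylpent-4-ynoic acid
Conditions: LiOH, THF/MeOH/H2O, 0 °C to rt; 1 M HCl
Reagents that add atoms: lithium hydroxide, [Li+].[OH-]
Why: Saponification, with hydroxide also cleaving the alkynyl C–Si bond (protodesilylation); the temperature is kept at or below rt to avoid retro-aldol cleavage.

Step 11
Reactants: 30 3-hydroxy-2-methylpent-4-ynoic acid
Product: 31 (5E)-4-hydroxy-5-(iodomethylidene)-3-methyloxolan-2-one
Conditions: I2, NaHCO3, MeCN, 0 °C to rt, dark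
Reagents that add atoms: iodine, II
Why: Iodolactonisation, 5-exo-dig: the carboxylate attacks C5 of the iodine-activated terminal alkyne from the side opposite to iodine, so O1 and I end up trans, which is the E geometry. The 6-endo mode would need attack at the unsubstituted terminal carbon and is disfavoured for terminal 4-alkynoic acids.

Step 12
Reactants: 31 (5E)-4-hydroxy-5-(iodomethylidene)-3-methyloxolan-2-one
Product: 32 (5E)-4-hydroxy-5-(iodomethylidene)-3-methylfuran-2(5H)-one
Conditions: Dess–Martin periodinane, CH2Cl2, 0 °C to rt, dark
Reagents that add atoms: none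
Why: Dess–Martin oxidation of the C4 carbinol; the 2,4-dione enolises at once to the tetronic acid, which erases C3 and C4. The neutral, non-nucleophilic conditions leave the C6–I bond and its geometry alone.

Step 13
Reactants: 32 (5E)-4-hydroxy-5-(iodomethylidene)-3-methylfuran-2(5H)-one
Product: 33 (5E)-5-(iodomethylidene)-3-methyl-4-[2-(trimethylsilyl)ethoxy]furan-2(5H)-one
Conditions: Me3SiCH2CH2OH, PPh3, DIAD, THF, 0 °C, dark
Reagents that add atoms: 2-(trimethylsilyl)ethanol, C[Si](C)(C)CCO
Why: Mitsunobu O-alkylation of a vinylogous acid (pKa near 4) by a primary alcohol; alkylation at O4 gives the conjugated 4-alkoxyfuran-2(5H)-one, the usual outcome for tetronic acids.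

Step 14
Reactants: 25 3-[(4Z,6E,8S,12R)-12-iodo-4,8-dimethyltrideca-4,6-dien-1-yl]furan; 33 (5E)-5-(iodomethylidene)-3-methyl-4-[2-(trimethylsilyl)ethoxy]furan-2(5H)-one
Product: 36 (5E)-5-[(2R,6S,7E,9Z)-13-(furan-3-yl)-2,6,10-trimethyltrideca-7,9-dien-1-ylidene]-3-methyl-4-[2-(trimethylsilyl)ethoxy]furan-2(5H)-one, via secondary alkyllithium 34 (not isolated), via mixed dialkylzinc 35 (not isolated)
Conditions: t-BuLi (2.2 equiv), pentane/Et2O 3:2, −100 °C; Me3SiCH2ZnBr·LiBr, −100 to −30 °C; 33, PdCl2(IPent)(3-chloropyridine) (5 mol %), THF, −25 °C to rt, dark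
Reagents that add atoms: none
Why: Stereoretentive Negishi coupling of a configurationally defined secondary alkylzinc with an alkenyl iodide; the closest known reaction type is the coupling of enantioenriched 2-alkylzinc reagents, made in the same way, with simple alkenyl iodides. Iodine–lithium exchange on 25 at −100 °C is faster than inversion of the secondary carbanion, addition to the diene or metalation of ring B, and gives 34 with retention; immediate transmetalation fixes the configuration in the covalent C7–Zn bond of 35, whose Me3SiCH2 group has no β-hydrogen and is not transferred. Zerovalent palladium inserts into the C6–I bond of 33 with retention of the E geometry, C7 passes from zinc to palladium through a closed four-centre transition state with retention, and reductive elimination forms C6–C7. The step closes no ring and creates no new stereocentre: C7 (R) is carried over from 25 and 5E from the anti iodolactonisation of step 11, so neither depends on the thermodynamic preference for 5Z. It needs branched rather than linear coupling, which the very bulky IPent ligand secures by making reductive elimination faster than β-hydride elimination and re-insertion. It needs selectivity for C–I over the lactone and the 1,6-acceptor of ring A, which the low nucleophilicity of a dialkylzinc secures.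

Step 15
Reactants: 36 (5E)-5-[(2R,6S,7E,9Z)-13-(furan-3-yl)-2,6,10-trimethyltrideca-7,9-dien-1-ylidene]-3-methyl-4-[2-(trimethylsilyl)ethoxy]furan-2(5H)-one
Product: 37 (5E)-5-[(2R,6S,7E,9Z)-13-(furan-3-yl)-2,6,10-trimethyltrideca-7,9-dien-1-ylidene]-4-hydroxy-3-methylfuran-2(5H)-one
Conditions: Bu4NF, THF, 0 °C, dark; cold 0.5 M HCl, brief
Reagents that add atoms: none
Why: Fluoride attacks silicon and the 2-silylethyl group fragments to ethene and Me3SiF, releasing the tetronate anion, which is no longer a 1,6-acceptor and so should hold the 5E geometry. Brief cold acidification gives 37 without exposing ring B or the diene to strong acid.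

## Compound list

1 | 2-(tert-butyldimethylsilyl)-1,3-dithiane | CC(C)(C)[Si](C)(C)C1SCCCS1 | starting material
2 | (S)-2-methyloxirane | C[C@H]1CO1 | starting material
3 | (R)-2-methyloxirane | C[C@@H]1CO1 | starting material
4 | 2-lithio-2-(tert-butyldimethylsilyl)-1,3-dithiane | [Li]C1([Si](C)(C)C(C)(C)C)SCCCS1 | intermediate
5 | lithium (2S)-1-[2-(tert-butyldimethylsilyl)-1,3-dithian-2-yl]propan-2-olate | [Li]O[C@@H](C)CC1([Si](C)(C)C(C)(C)C)SCCCS1 | intermediate
6 | 2-lithio-2-[(2S)-2-(tert-butyldimethylsilyloxy)propyl]-1,3-dithiane | [Li]C1(C[C@H](C)O[Si](C)(C)C(C)(C)C)SCCCS1 | intermediate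
7 | (2R)-1-{2-[(2S)-2-(tert-butyldimethylsilyloxy)propyl]-1,3-dithian-2-yl}propan-2-ol | CC(C)(C)[Si](C)(C)O[C@@H](C)CC1(C[C@@H](C)O)SCCCS1 | intermediate
8 | (2R,6S)-6-(tert-butyldimethylsilyloxy)heptan-2-ol | CC(C)(C)[Si](C)(C)O[C@@H](C)CCC[C@@H](C)O | intermediate
9 | tert-butyl{[(2S,6S)-6-iodoheptan-2-yl]oxy}dimethylsilane | CC(C)(C)[Si](C)(C)O[C@@H](C)CCC[C@H](C)I | intermediate
10 | 3-bromofuran | Brc1ccoc1 | starting material
11 | 1,3-dibromopropane | BrCCCBr | starting material
12 | 3-lithiofuran | [Li]c1ccoc1 | intermediate
13 | 3-(3-bromopropyl)furan | BrCCCc1ccoc1 | intermediate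
14 | propyne | CC#C | starting material
15 | (E)-1,2-dichloroethene | Cl/C=C/Cl | starting material
16 | [3-(furan-3-yl)propyl]magnesium bromide | Br[Mg]CCCc1ccoc1 | intermediate
17 | [3-(furan-3-yl)propyl]copper | [Cu]CCCc1ccoc1 | intermediate
18 | [(1Z)-5-(furan-3-yl)-2-methylpent-1-en-1-yl]copper | [Cu]/C=C(/C)CCCc1ccoc1 | intermediate
19 | [(1Z)-5-(furan-3-yl)-2-methylpent-1-en-1-yl]zinc bromide | Br[Zn]/C=C(/C)CCCc1ccoc1 | intermediate
20 | 3-[(4Z,6E)-7-chloro-4-methylhepta-4,6-dien-1-yl]furan | Cl/C=C/C=C(/C)CCCc1ccoc1 | intermediate
21 | 6-(tert-butyldimethylsilyloxy)heptan-2-yllithium, configuration of 9 retained at both centres | CC(C)(C)[Si](C)(C)O[C@@H](C)CCC[C@H](C)[Li] | intermediate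
22 | [6-(tert-butyldimethylsilyloxy)heptan-2-yl][(trimethylsilyl)methyl]zinc, configuration of 9 retained | CC(C)(C)[Si](C)(C)O[C@@H](C)CCC[C@H](C)[Zn]C[Si](C)(C)C | intermediate
23 | tert-butyl{[(2S,6S,7E,9Z)-13-(furan-3-yl)-6,10-dimethyltrideca-7,9-dien-2-yl]oxy}dimethylsilane | CC(C)(C)[Si](C)(C)O[C@@H](C)CCC[C@H](C)/C=C/C=C(/C)CCCc1ccoc1 | intermediate
24 | (2S,6S,7E,9Z)-13-(furan-3-yl)-6,10-dimethyltrideca-7,9-dien-2-ol | O[C@@H](C)CCC[C@H](C)/C=C/C=C(/C)CCCc1ccoc1 | intermediate
25 | 3-[(4Z,6E,8S,12R)-12-iodo-4,8-dimethyltrideca-4,6-dien-1-yl]furan | I[C@H](C)CCC[C@H](C)/C=C/C=C(/C)CCCc1ccoc1 | intermediate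
26 | ethyl propanoate | CCC(=O)OCC | starting material
27 | 3-(trimethylsilyl)prop-2-ynal | C[Si](C)(C)C#CC=O | starting material
28 | lithium enolate of ethyl propanoate | CC=C(OCC)O[Li] | intermediate
29 | ethyl 3-hydroxy-2-methyl-5-(trimethylsilyl)pent-4-ynoate (racemic diastereomer mixture) | CCOC(=O)C(C)C(O)C#C[Si](C)(C)C | intermediate
30 | 3-hydroxy-2-methylpent-4-ynoic acid (racemic diastereomer mixture) | OC(=O)C(C)C(O)C#C | intermediate
31 | (5E)-4-hydroxy-5-(iodomethylidene)-3-methyloxolan-2-one (racemic diastereomer mixture at C3/C4) | CC1C(O)/C(=C\I)OC1=O | intermediate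
32 | (5E)-4-hydroxy-5-(iodomethylidene)-3-methylfuran-2(5H)-one | CC1=C(O)/C(=C\I)OC1=O | intermediate
33 | (5E)-5-(iodomethylidene)-3-methyl-4-[2-(trimethylsilyl)ethoxy]furan-2(5H)-one | CC1=C(OCC[Si](C)(C)C)/C(=C\I)OC1=O | intermediate
34 | (7E,9Z)-13-(furan-3-yl)-6,10-dimethyltrideca-7,9-dien-2-yllithium, configuration of 25 retained at both centres | [Li][C@H](C)CCC[C@H](C)/C=C/C=C(/C)CCCc1ccoc1 | intermediate
35 | [(7E,9Z)-13-(furan-3-yl)-6,10-dimethyltrideca-7,9-dien-2-yl][(trimethylsilyl)methyl]zinc, configuration of 25 retained | C[Si](C)(C)C[Zn][C@H](C)CCC[C@H](C)/C=C/C=C(/C)CCCc1ccoc1 | intermediate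
36 | (5E)-5-[(2R,6S,7E,9Z)-13-(furan-3-yl)-2,6,10-trimethyltrideca-7,9-dien-1-ylidene]-3-methyl-4-[2-(trimethylsilyl)ethoxy]furan-2(5H)-one | CC1=C(OCC[Si](C)(C)C)/C(=C\[C@H](C)CCC[C@H](C)/C=C/C=C(/C)CCCc2ccoc2)OC1=O | intermediate
37 | (5E)-5-[(2R,6S,7E,9Z)-13-(furan-3-yl)-2,6,10-trimethyltrideca-7,9-dien-1-ylidene]-4-hydroxy-3-methylfuran-2(5H)-one | CC1=C(O)/C(=C\[C@H](C)CCC[C@H](C)/C=C/C=C(/C)CCCc2ccoc2)OC1=O | target

## Step count and least certain steps

Total step count: 15. Longest linear sequence: 8 steps (1, 2, 3, 6, 7, 8, 14, 15).

**Step 14 (key).**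
- What may go wrong: insertion and transmetalation at the hindered C6 position, cis to the 4-alkoxy group, may be slow. β-Hydride elimination and re-insertion could then move palladium along the chain, with loss of the branched connectivity and of the C7 configuration.
- Charge separation in the push–pull alkenylpalladium species could allow rotation about C5=C6, with loss of the E geometry.
- Partial inversion of 34 before transmetalation would also erode C7.
- Fallback: it sets out from 31 and 25 and comes back at 37. The hydroxyl of 31 would be silylated (Et3SiCl, imidazole) to the triethylsilyl ether F1, whose C6–I bond is flanked by an sp3 C4 and is not part of a conjugated acceptor. Zinc reagent 35, made from 25 as in step 14, would be coupled with it to give the enol lactone F2. Buffered fluoride (Bu4NF/AcOH) would free the alcohol F3, and Dess–Martin oxidation would give 37 directly, with the C3 and C4 centres erased on enolisation.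

**Step 6.**
- What may go wrong: insertion into the C12–Cl bond may be slower than for an iodide. Zinc reagent 22 would then age, with slow epimerisation at C11 or protonation, and homocoupling of 20 could compete.
- Fallback: it sets out from 9 (through 22) and comes back at 23. Reagent 22 would be coupled with commercial (E)-(2-bromovinyl)trimethylsilane to give the vinylsilane F4. Iododesilylation with N-iodosuccinimide in MeCN would give the (E)-vinyl iodide F5 with retention. F5 would then be joined with alkenylzinc 19 under Pd(PPh3)4, so the chain is closed at C13–C14 instead of C11–C12.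

**Step 5.**
- What may go wrong: substitution of both chlorides of 15, oxidative dimerisation of 18, or incomplete regioselectivity of the carbocupration, which would place methyl and chain wrongly.
- Fallback: it sets out from 13 (through 18) and comes back at 23. Intermediate 18 would be quenched with I2 to the isolable (Z)-vinyl iodide F6. A Stille coupling with commercial (E)-1,2-bis(tributylstannyl)ethene would give the dienylstannane F7. Tin–iodine exchange with I2 would give the iododiene F8, which takes the place of 20 in step 6.

**Step 12.**
- What may go wrong: loss of water across C3–C4 from the β-hydroxy lactone, isomerisation or loss of the C6–I bond in the acidic product, and losses on isolating a polar acid.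
- Fallback: it sets out from 29 and comes back at 33, with the oxidation placed before ring closure. Compound 29 would be oxidised (Dess–Martin periodinane) to the β-keto ester F9. Mitsunobu O-alkylation with Me3SiCH2CH2OH would give the (E)-enol ether F10. LiOH would remove the ester and the alkynyl silyl group to give the enynoic acid F11, and iodolactonisation (I2, NaHCO3) would close ring A anti to give 33.

**Step 15.**
- What may go wrong: reversible addition of fluoride or adventitious hydroxide to C6 of the still protected 1,6-acceptor, followed by rotation and loss of the nucleophile. This would drain 5E into 5Z before the silyl group has left.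
- Fallback: it sets out from 32 and 25 and comes back at 37, without any enol protecting group. Compound 32 would be deprotonated with LiN(SiMe3)2 to the lithium tetronate F12. That salt would be coupled as such with 35 under the conditions of step 14, and cold acidification would give 37. Steps 13 and 15 then fall away.

## Further compounds

F1 | step 14 | (5E)-5-(iodomethylidene)-3-methyl-4-(triethylsilyloxy)oxolan-2-one (diastereomer mixture at C3/C4) | CC1C(O[Si](CC)(CC)CC)/C(=C\I)OC1=O
F2 | step 14 | (5E)-5-[(2R,6S,7E,9Z)-13-(furan-3-yl)-2,6,10-trimethyltrideca-7,9-dien-1-ylidene]-3-methyl-4-(triethylsilyloxy)oxolan-2-one (mixture at C3/C4) | CC1C(O[Si](CC)(CC)CC)/C(=C\[C@H](C)CCC[C@H](C)/C=C/C=C(/C)CCCc2ccoc2)OC1=O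
F3 | step 14 | (5E)-5-[(2R,6S,7E,9Z)-13-(furan-3-yl)-2,6,10-trimethyltrideca-7,9-dien-1-ylidene]-4-hydroxy-3-methyloxolan-2-one (mixture at C3/C4) | CC1C(O)/C(=C\[C@H](C)CCC[C@H](C)/C=C/C=C(/C)CCCc2ccoc2)OC1=O
F4 | step 6 | tert-butyldimethyl{[(2S,6S,7E)-6-methyl-8-(trimethylsilyl)oct-7-en-2-yl]oxy}silane | CC(C)(C)[Si](C)(C)O[C@@H](C)CCC[C@H](C)/C=C/[Si](C)(C)C
F5 | step 6 | tert-butyl{[(2S,6S,7E)-8-iodo-6-methyloct-7-en-2-yl]oxy}dimethylsilane | CC(C)(C)[Si](C)(C)O[C@@H](C)CCC[C@H](C)/C=C/I
F6 | step 5 | 3-[(4Z)-5-iodo-4-methylpent-4-en-1-yl]furan | I/C=C(/C)CCCc1ccoc1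
F7 | step 5 | tributyl[(1E,3Z)-7-(furan-3-yl)-4-methylhepta-1,3-dien-1-yl]stannane | CCCC[Sn](CCCC)(CCCC)/C=C/C=C(/C)CCCc1ccoc1
F8 | step 5 | 3-[(4Z,6E)-7-iodo-4-methylhepta-4,6-dien-1-yl]furan | I/C=C/C=C(/C)CCCc1ccoc1
F9 | step 12 | ethyl 2-methyl-3-oxo-5-(trimethylsilyl)pent-4-ynoate | CCOC(=O)C(C)C(=O)C#C[Si](C)(C)C
F10 | step 12 | ethyl (2E)-2-methyl-5-(trimethylsilyl)-3-[2-(trimethylsilyl)ethoxy]pent-2-en-4-ynoate | CCOC(=O)/C(C)=C(OCC[Si](C)(C)C)\C#C[Si](C)(C)C
F11 | step 12 | (2E)-2-methyl-3-[2-(trimethylsilyl)ethoxy]pent-2-en-4-ynoic acid | OC(=O)/C(C)=C(OCC[Si](C)(C)C)\C#C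
F12 | step 15 | lithium (2E)-2-(iodomethylidene)-4-methyl-5-oxo-2,5-dihydrofuran-3-olate | CC1=C([O-])/C(=C\I)OC1=O.[Li+]
A1 | alternative 1 | (2R,6S,7E,9Z)-13-(furan-3-yl)-2,6,10-trimethyltrideca-7,9-dienal | O=C[C@H](C)CCC[C@H](C)/C=C/C=C(/C)CCCc1ccoc1
A2 | alternative 1 | 4-methoxy-3-methylfuran-2(5H)-one | COC1=C(C)C(=O)OC1
A3 | alternative 1 | 5-[(2R,6S,7E,9Z)-13-(furan-3-yl)-1-hydroxy-2,6,10-trimethyltrideca-7,9-dien-1-yl]-4-methoxy-3-methylfuran-2(5H)-one | COC1=C(C)C(=O)OC1C(O)[C@H](C)CCC[C@H](C)/C=C/C=C(/C)CCCc2ccoc2
A4 | alternative 2 | meso-(2R,6S)-2,6-dimethylheptane-1,7-diol | OC[C@H](C)CCC[C@H](C)CO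
A5 | alternative 2 | (2R,6S)-7-hydroxy-2,6-dimethylheptyl acetate | CC(=O)OC[C@H](C)CCC[C@H](C)CO
A6 | alternative 3 | (2E,6R,10S,11E,13Z)-17-(furan-3-yl)-3-methoxy-2,6,10,14-tetramethylheptadeca-2,11,13-trien-4-ynoic acid | OC(=O)/C(C)=C(OC)\C#C[C@H](C)CCC[C@H](C)/C=C/C=C(/C)CCCc1ccoc1
A7 | alternative 3 | (5Z)-5-[(2R,6S,7E,9Z)-13-(furan-3-yl)-2,6,10-trimethyltrideca-7,9-dien-1-ylidene]-4-methoxy-3-methylfuran-2(5H)-one | CC1=C(OC)/C(=C/[C@H](C)CCC[C@H](C)/C=C/C=C(/C)CCCc2ccoc2)OC1=O
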